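**Plan**
- Retrosynthesis: after removal of four silicon-based protecting groups, the 2H-pyran ring is cut at O1–C2 and C4–C4a. This gives a protected dihydrochalcone phenol (7) and a C10 enal (14); 7 is cut at Cα–Cβ of its propanone chain (aldol, then hydrogenation) and 14 goes back to geranyl acetate.
- Enabling feature: in ring A, C8a (bearing O1) lies between oxygenated C8 and unsubstituted C4a, so the C8a phenol has one open ortho carbon. C4–C3–C2, with the C2 methyl and side chain, is the skeleton of a β,β-disubstituted enal.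
- Forward order: the aryl–C3–aryl chain is assembled first (steps 1–4) and the enal separately (steps 5–8). The only new ring, the pyran, closes in step 9 by ortho-aldol, quinone methide formation and oxa-6π closure; step 10 removes all protecting groups.
- Stereochemistry: C2 (R), the only stereocentre, is to be set during ring closure by a chiral phosphoric acid. The two E alkenes come from geranyl acetate and from a selenoxide syn-elimination.

Key step: step 9

Remark: the sense of induction of the chiral acid cannot be derived from precedent; the enantiomer of the acid is chosen to give the (2R)-chromene.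
Abbreviations: SEM = 2-(trimethylsilyl)ethoxymethyl; TES = triethylsilyl. Chromene numbering: O1, C2, C3, C4, C4a, C5–C8, C8a.

Step 1
Reactants: 1 3,4-dihydroxybenzaldehyde
Product: 2 3-hydroxy-4-(SEM-oxy)benzaldehyde
Conditions: SEMCl (1.05 equiv), K2CO3 (1.1 equiv), acetone, 0 °C to rt
Reagents that add atoms: 2-(trimethylsilyl)ethoxymethyl chloride (SEMCl), C[Si](C)(C)CCOCCl
Why: Williamson-type O-alkylation; the 4-OH, para to the formyl group, is the more acidic phenol, so one equivalent of carbonate should form the 4-phenoxide, which is alkylated selectively, as is well known for benzyl, allyl and alkoxymethyl halides on this aldehyde.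

Step 2
Reactants: 3 2,4-dihydroxyacetophenone
Product: 4 1-[2,4-bis(SEM-oxy)phenyl]ethan-1-one
Conditions: NaH (2.2 equiv), SEMCl (2.3 equiv), DMF, 0 °C to rt
Reagents that add atoms: 2-(trimethylsilyl)ethoxymethyl chloride (SEMCl), C[Si](C)(C)CCOCCl
Why: Double O-alkylation of the sodium phenoxides; NaH is needed because the 2-OH is hydrogen-bonded to the ketone, and limiting the base to the two phenols leaves the methyl ketone untouched.

Step 3
Reactants: 2 3-hydroxy-4-(SEM-oxy)benzaldehyde; 4 1-[2,4-bis(SEM-oxy)phenyl]ethan-1-one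
Product: 6 (2E)-1-[2,4-bis(SEM-oxy)phenyl]-3-[3-hydroxy-4-(SEM-oxy)phenyl]prop-2-en-1-one, via aldol adduct 5 (not isolated)
Conditions: KOH (50% aq., 8 equiv), EtOH, rt; then 1 M HCl to pH 6, 0 °C
Reagents that add atoms: none
Why: Claisen–Schmidt condensation; the enolate of 4 adds to the aldehyde, which stays electrophilic because its phenoxide is meta to the formyl group (as with isovanillin), and E1cB loss of water from 5 should give the (E)-chalcone, the SEM acetals being stable to base.

Step 4
Reactants: 6 (2E)-chalcone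
Product: 7 1-[2,4-bis(SEM-oxy)phenyl]-3-[3-hydroxy-4-(SEM-oxy)phenyl]propan-1-one
Conditions: H2 (1 atm), 10% Pd/C, Ph2S (cat.), EtOAc, rt
Reagents that add atoms: none
Why: Heterogeneous catalytic hydrogenation of the enone C=C; sulfide-poisoned Pd/C reduces conjugated alkenes without touching aryl ketones, and SEM ethers are inert to hydrogenation.

Step 5
Reactants: 8 geranyl acetate, (2E)-3,7-dimethylocta-2,6-dien-1-yl acetate
Product: 11 (2E,5E)-7-hydroxy-3,7-dimethylocta-2,5-dien-1-yl acetate, via hydroxy selenide 9 (not isolated), via selenoxide 10 (not isolated)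
Conditions: PhSeCl (1.1 equiv), MeCN/H2O 5:1, 0 °C to rt; then NaHCO3, 30% aq. H2O2, THF, 0 °C to rt
Reagents that add atoms: water, O
Why: Markovnikov hydroxyselenation of the more electron-rich 6,7-alkene (the 2,3-alkene is deactivated by the allylic acetate) puts OH on C7 and PhSe on C6, and oxidation to the selenoxide followed by syn-elimination, which can only run toward C5, should give the (E)-configured tertiary allylic alcohol.

Step 6
Reactants: 11 (2E,5E)-7-hydroxy-3,7-dimethylocta-2,5-dien-1-yl acetate
Product: 12 (2E,5E)-3,7-dimethyl-7-(triethylsilyloxy)octa-2,5-dien-1-yl acetate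
Conditions: TESOTf (1.3 equiv), 2,6-lutidine (2 equiv), CH2Cl2, −78 to 0 °C
Reagents that add atoms: triethylsilyl trifluoromethanesulfonate (TESOTf), CC[Si](CC)(CC)OS(=O)(=O)C(F)(F)F
Why: Silylation of a hindered tertiary alcohol with a silyl triflate and a hindered pyridine base is standard, and the acetate is inert.

Step 7
Reactants: 12 (2E,5E)-3,7-dimethyl-7-(triethylsilyloxy)octa-2,5-dien-1-yl acetate
Product: 13 (2E,5E)-3,7-dimethyl-7-(triethylsilyloxy)octa-2,5-dien-1-ol
Conditions: K2CO3 (0.3 equiv), MeOH, 0 °C to rt
Reagents that add atoms: none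
Why: Base-catalysed transesterification removes the primary acetate as methyl acetate, and a tertiary triethylsilyl ether is stable to K2CO3 in methanol.

Step 8
Reactants: 13 (2E,5E)-3,7-dimethyl-7-(triethylsilyloxy)octa-2,5-dien-1-ol
Product: 14 (2E,5E)-3,7-dimethyl-7-(triethylsilyloxy)octa-2,5-dienal
Conditions: MnO2 (activated, 15 equiv), CH2Cl2, rt
Reagents that add atoms: none
Why: Chemoselective MnO2 oxidation of a primary allylic alcohol to the enal with retention of the (2E) geometry, as in the oxidation of geraniol to geranial; the neutral conditions leave the skipped diene and the silyl ether alone.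

Step 9
Reactants: 7 1-[2,4-bis(SEM-oxy)phenyl]-3-[3-hydroxy-4-(SEM-oxy)phenyl]propan-1-one; 14 (2E,5E)-3,7-dimethyl-7-(triethylsilyloxy)octa-2,5-dienal (1.3 equiv)
Product: 17 1-[2,4-bis(SEM-oxy)phenyl]-3-{(2R)-2-methyl-2-[(2E)-4-methyl-4-(triethylsilyloxy)pent-2-en-1-yl]-8-(SEM-oxy)-2H-chromen-5-yl}propan-1-one, via benzodioxaborin 15 (not isolated), via ortho-quinone methide 16 (not isolated)
Conditions: PhB(OH)2 (1.0 equiv), 3,3'-bis(2,4,6-triisopropylphenyl)-1,1'-binaphthalene-2,2'-diyl hydrogen phosphate (10 mol%) of the enantiomeric series that leads to the (2R)-chromene, 5 Å MS, toluene, 70 °C, dark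
Reagents that add atoms: none
Why: Proposed new method: PhB(OH)2 esterifies the C8a hydroxyl of 7 and delivers the aldehyde carbon of 14 through a six-membered transition state to the only free ortho carbon (C4–C4a bond, benzodioxaborin 15); the chiral phosphoric acid, taking the role a carboxylic acid plays in the racemic protocol, ionises the benzylic C4–O bond to ortho-quinone methide 16, and PhB(OH)2 is returned on work-up. The closest known reaction types are the racemic PhB(OH)2/carboxylic acid condensation of phenols with citral-type enals to 2,2-disubstituted 2H-chromenes and chiral phosphoric acid control of additions to ortho-quinone methides generated in situ; an enantioselective form of this closure is not established. The 2H-pyran ring closes by thermal disrotatory oxa-6π electrocyclisation of the 1-oxatriene (O1–C2 bond), driven by rearomatisation of ring A. C2 is the only new stereocentre and should be controlled by the phosphate, which is hydrogen-bonded to (or ion-paired with, possibly through boron) the quinone methide oxygen from the moment of ionisation, so that closure occurs inside the chiral pocket before the free oxatriene can close unselectively; with the (2E) alkene of fixed geometry one helical sense of the s-cis,s-cis oxatriene leads to (2R). Regioselectivity is needed and is secured by the boron template (ortho, not para) and by C8 carrying OSEM, chemoselectivity by ring B having no free phenol, and the moderate acidity of the phosphoric acid and the absence of amine catalysts should spare the SEM acetals, the tertiary allylic silyl ether and the skipped diene of 14.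

Step 10
Reactants: 17 protected (2R)-chromene
Product: 18 1-(2,4-dihydroxyphenyl)-3-{(2R)-8-hydroxy-2-[(2E)-4-hydroxy-4-methylpent-2-en-1-yl]-2-methyl-2H-chromen-5-yl}propan-1-one
Conditions: n-Bu4NF (1 M in THF, 12 equiv), DMPU, 60 °C; then aq. NH4Cl
Reagents that add atoms: none
Why: Fluoride-induced desilylation; the tertiary triethylsilyl ether is cleaved directly and each aryl SEM ether fragments (loss of fluorotrimethylsilane and ethylene, then of formaldehyde) with phenoxide as a good leaving group, while the non-acidic medium spares the tertiary allylic alcohol and the chromene and leaves C2 untouched.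

**Compound list**
1 | 3,4-dihydroxybenzaldehyde | O=Cc1ccc(O)c(O)c1 | starting material
2 | 3-hydroxy-4-(SEM-oxy)benzaldehyde | O=Cc1ccc(OCOCC[Si](C)(C)C)c(O)c1 | intermediate
3 | 2,4-dihydroxyacetophenone | CC(=O)c1ccc(O)cc1O | starting material
4 | 1-[2,4-bis(SEM-oxy)phenyl]ethan-1-one | CC(=O)c1ccc(OCOCC[Si](C)(C)C)cc1OCOCC[Si](C)(C)C | intermediate
5 | 1-[2,4-bis(SEM-oxy)phenyl]-3-hydroxy-3-[3-hydroxy-4-(SEM-oxy)phenyl]propan-1-one (racemic aldol adduct, not isolated) | OC(CC(=O)c1ccc(OCOCC[Si](C)(C)C)cc1OCOCC[Si](C)(C)C)c1ccc(OCOCC[Si](C)(C)C)c(O)c1 | intermediate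
6 | (2E)-1-[2,4-bis(SEM-oxy)phenyl]-3-[3-hydroxy-4-(SEM-oxy)phenyl]prop-2-en-1-one | O=C(/C=C/c1ccc(OCOCC[Si](C)(C)C)c(O)c1)c1ccc(OCOCC[Si](C)(C)C)cc1OCOCC[Si](C)(C)C | intermediate
7 | 1-[2,4-bis(SEM-oxy)phenyl]-3-[3-hydroxy-4-(SEM-oxy)phenyl]propan-1-one | Oc1cc(CCC(=O)c2ccc(OCOCC[Si](C)(C)C)cc2OCOCC[Si](C)(C)C)ccc1OCOCC[Si](C)(C)C | intermediate
8 | geranyl acetate, (2E)-3,7-dimethylocta-2,6-dien-1-yl acetate | CC(C)=CCC/C(C)=C/COC(C)=O | starting material
9 | (2E)-7-hydroxy-3,7-dimethyl-6-(phenylselanyl)oct-2-en-1-yl acetate (racemic, not isolated) | CC(=O)OC/C=C(\C)CCC([Se]c1ccccc1)C(C)(C)O | intermediate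
10 | (2E)-7-hydroxy-3,7-dimethyl-6-(phenylseleninyl)oct-2-en-1-yl acetate (selenoxide, not isolated) | CC(=O)OC/C=C(\C)CCC([Se](=O)c1ccccc1)C(C)(C)O | intermediate
11 | (2E,5E)-7-hydroxy-3,7-dimethylocta-2,5-dien-1-yl acetate | CC(=O)OC/C=C(\C)C/C=C/C(C)(C)O | intermediate
12 | (2E,5E)-3,7-dimethyl-7-(triethylsilyloxy)octa-2,5-dien-1-yl acetate | CC(=O)OC/C=C(\C)C/C=C/C(C)(C)O[Si](CC)(CC)CC | intermediate
13 | (2E,5E)-3,7-dimethyl-7-(triethylsilyloxy)octa-2,5-dien-1-ol | OC/C=C(\C)C/C=C/C(C)(C)O[Si](CC)(CC)CC | intermediate
14 | (2E,5E)-3,7-dimethyl-7-(triethylsilyloxy)octa-2,5-dienal | CC(C)(O[Si](CC)(CC)CC)/C=C/C/C(C)=C/C=O | intermediate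
15 | 4-[(1E,4E)-2,6-dimethyl-6-(triethylsilyloxy)hepta-1,4-dien-1-yl]-2-phenyl-8-(SEM-oxy)-5-{3-oxo-3-[2,4-bis(SEM-oxy)phenyl]propyl}-4H-1,3,2-benzodioxaborin (racemic at C4, not isolated) | CC(C)(O[Si](CC)(CC)CC)/C=C/C/C(C)=C/C1OB(c2ccccc2)Oc2c(OCOCC[Si](C)(C)C)ccc(CCC(=O)c3ccc(OCOCC[Si](C)(C)C)cc3OCOCC[Si](C)(C)C)c21 | intermediate
16 | (6Z)-6-[(2E,5E)-3,7-dimethyl-7-(triethylsilyloxy)octa-2,5-dien-1-ylidene]-2-(SEM-oxy)-5-{3-oxo-3-[2,4-bis(SEM-oxy)phenyl]propyl}cyclohexa-2,4-dien-1-one (ortho-quinone methide, not isolated) | CC(C)(O[Si](CC)(CC)CC)/C=C/C/C(C)=C/C=C1\C(=O)C(OCOCC[Si](C)(C)C)=CC=C1CCC(=O)c1ccc(OCOCC[Si](C)(C)C)cc1OCOCC[Si](C)(C)C | intermediate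
17 | 1-[2,4-bis(SEM-oxy)phenyl]-3-{(2R)-2-methyl-2-[(2E)-4-methyl-4-(triethylsilyloxy)pent-2-en-1-yl]-8-(SEM-oxy)-2H-chromen-5-yl}propan-1-one | CC(C)(O[Si](CC)(CC)CC)/C=C/C[C@]1(C)C=Cc2c(CCC(=O)c3ccc(OCOCC[Si](C)(C)C)cc3OCOCC[Si](C)(C)C)ccc(OCOCC[Si](C)(C)C)c2O1 | intermediate
18 | 1-(2,4-dihydroxyphenyl)-3-{(2R)-8-hydroxy-2-[(2E)-4-hydroxy-4-methylpent-2-en-1-yl]-2-methyl-2H-chromen-5-yl}propan-1-one | CC(C)(O)/C=C/C[C@]1(C)C=Cc2c(CCC(=O)c3ccc(O)cc3O)ccc(O)c2O1 | target

Total step count: 10. Longest linear sequence: 6 steps (steps 5, 6, 7, 8, 9, 10 from geranyl acetate); the aryl branch (steps 1–4) is convergent.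

**Steps most likely to fail**

1. Step 9. Several processes may defeat it:
   - unselective closure of the free oxatriene may outrun the acid-bound pathway;
   - the phosphate may discriminate poorly between the methyl and CH2 substituents at C2;
   - the enantiomeric excess may erode through thermal or photochemical ring-opening and reclosure of the chromene;
   - the ortho-aldol may be slow at the hindered C4a, or a silyl group may be lost under acid.

   Fallback with known chemistry, setting out from 7 and 14: condensation under the racemic protocol (PhB(OH)2, catalytic propionic acid, toluene, reflux, Dean–Stark) should give the racemic protected chromene F1. This is resolved by preparative HPLC on an amylose tris(3,5-dimethylphenylcarbamate) stationary phase. The (2R)-enantiomer is assigned by chiroptical comparison after deprotection, and the fallback rejoins the route at 17.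

2. Step 10. Fragmentation of the non-chelated aryl SEM ethers may be incomplete, the formaldehyde released may hydroxymethylate the electron-rich resorcinol phenoxide, or the phenoxides may be oxidised in the hot basic medium. Fallback, setting out from 17: non-basic, chelation-assisted Lewis acid cleavage of the three SEM ethers with MgBr2·OEt2 in Et2O/MeNO2 at rt should give the triethylsilyl-protected triphenol F2. Its silyl ether is then removed with acetic acid-buffered n-Bu4NF in THF at 0 °C, which gives 18 directly.

3. Step 5. Water may lose out to chloride in capturing the seleniranium ion, the 2,3-alkene may react or take part in cyclisation under the acid released, or the product alkene may be over-oxidised by the peroxide/seleninic acid mixture. Fallback, setting out from 8: epoxidation of the more electron-rich 6,7-alkene with mCPBA (1.0 equiv, NaHCO3, CH2Cl2, 0 °C) should give the 6,7-epoxide F3. Opening at the less hindered C6 with the selenolate from PhSeSePh and NaBH4 in EtOH gives hydroxy selenide 9, now isolated, where the fallback rejoins the route; oxidation with H2O2 in THF then leads through 10 to 11.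

**Further compounds**
F1 | step 9 | racemic 1-[2,4-bis(SEM-oxy)phenyl]-3-{2-methyl-2-[(2E)-4-methyl-4-(triethylsilyloxy)pent-2-en-1-yl]-8-(SEM-oxy)-2H-chromen-5-yl}propan-1-one | CC(C)(O[Si](CC)(CC)CC)/C=C/CC1(C)C=Cc2c(CCC(=O)c3ccc(OCOCC[Si](C)(C)C)cc3OCOCC[Si](C)(C)C)ccc(OCOCC[Si](C)(C)C)c2O1
F2 | step 10 | 1-(2,4-dihydroxyphenyl)-3-{(2R)-8-hydroxy-2-methyl-2-[(2E)-4-methyl-4-(triethylsilyloxy)pent-2-en-1-yl]-2H-chromen-5-yl}propan-1-one | CC(C)(O[Si](CC)(CC)CC)/C=C/C[C@]1(C)C=Cc2c(CCC(=O)c3ccc(O)cc3O)ccc(O)c2O1
F3 | step 5 | (2E)-6,7-epoxy-3,7-dimethyloct-2-en-1-yl acetate (racemic) | CC(=O)OC/C=C(\C)CCC1OC1(C)C
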